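**Retrosynthetic overview**

1. The target spirodilactone is opened at ring B (C1 carboxyl onto the tertiary C3–OH, closed last) and then at ring A (C3 carboxyl onto C5–OH, closed first). This leads back to a masked open-chain tetrahydroxy-tricarboxylate, and both lactonizations run as one acid cascade in the order expected for the presumed biogenesis from the alkylcitrate-type seco acid.
2. The masked seco compound is cut at C2–C3 (the citrate-synthase-type bond): lithium enolate of di-tert-butyl L-tartrate acetonide (C1, C2) plus methyl (R)-4-silyloxy-2-oxotetradec-13-enoate (C3–C15). Aldol and cascade share one flask.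
3. The keto ester comes from a dithiane linchpin coupling: 2-silyl-1,3-dithiane (C3), (R)-2-(dec-9-enyl)oxirane (C4–C15) and methyl chloroformate (the C3 carboxyl), with silyl transfer to O5 built in.
4. The epoxide comes from (R)-epichlorohydrin (C4–C6) and non-8-enylmagnesium bromide (C7–C15).
5. C5 and C1 come from the chiral pool; C2 and C3 are set in the aldol; ring order is A, then B.

Assumption: seco-acid numbering C1–C15 is used (C1, C2, C3 carry the carboxyls; target = 1R,2R,3S,5R), and compounds 1, 2, 6, 7 and 13 are taken as purchasable.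

**Route**

Step 1
Reactants: 1 9-bromonon-1-ene; 2 (R)-epichlorohydrin
Product: 5 (2R)-2-(dec-9-en-1-yl)oxirane, via non-8-en-1-ylmagnesium bromide 3 (not isolated), via (2R)-1-chlorododec-11-en-2-ol 4 (not isolated)
Conditions: 1, Mg, THF, 40 °C; then 2, CuI (5 mol%), THF, −40 → 0 °C; then 4 M aq NaOH, rt (same flask)
Reagents that add atoms: none
Why: Copper-catalysed Grignard opening of the epoxide at its unsubstituted carbon followed by Williamson ring closure of the chlorohydrin, neither of which breaks a bond at the carbinol carbon, so C5 (R) is taken unchanged from the chiral pool.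

Step 2
Reactants: 5 (2R)-2-(dec-9-en-1-yl)oxirane; 6 2-(tert-butyldimethylsilyl)-1,3-dithiane; 7 methyl chloroformate
Product: 11 methyl 2-[(2R)-2-(tert-butyldimethylsilyloxy)dodec-11-en-1-yl]-1,3-dithiane-2-carboxylate, via lithiated silyl dithiane 8 (not isolated), via lithium alkoxide adduct 9 (not isolated), via Brook-shifted lithiodithiane 10 (not isolated)
Conditions: 6, t-BuLi, Et2O, −78 → −45 °C; 5, Et2O, −78 → −25 °C; HMPA, THF, −78 °C; 7, −78 → −40 °C
Reagents that add atoms: none
Why: Anion relay linchpin coupling (Corey–Seebach umpolung plus 1,4-Brook rearrangement), in which the lithiated silyl dithiane opens the epoxide at CH2, HMPA then drives silicon from carbon to the new alkoxide, protecting O5 and regenerating a dithiane carbanion that is C-acylated by the chloroformate, with C5 untouched.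

Step 3
Reactants: 11 methyl 2-[(2R)-2-(tert-butyldimethylsilyloxy)dodec-11-en-1-yl]-1,3-dithiane-2-carboxylate
Product: 12 methyl (4R)-4-(tert-butyldimethylsilyloxy)-2-oxotetradec-13-enoate
Conditions: PhI(OCOCF3)2 (1.5 equiv), MeCN/H2O (9:1), 0 °C, 15 min; used promptly
Reagents that add atoms: water, O
Why: Oxidative dethioacetalization by the hypervalent iodine reagent (S-oxidation, then hydrolysis of the thionium ion) is much faster than any reaction at the isolated terminal alkene and leaves the silyl ether, the ester and C5 intact.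

Step 4
Reactants: 13 di-tert-butyl L-tartrate
Product: 14 di-tert-butyl (4R,5R)-2,2-dimethyl-1,3-dioxolane-4,5-dicarboxylate
Conditions: 2,2-dimethoxypropane, PPTS (cat.), CH2Cl2, 40 °C
Reagents that add atoms: 2,2-dimethoxypropane, COC(C)(C)OC
Why: Acid-catalysed transacetalization (isopropylidene acetal formation) of the trans diol under mild pyridinium catalysis, which spares the tert-butyl esters and does not touch the two (R) centres.

Step 5
Reactants: 14 di-tert-butyl (4R,5R)-2,2-dimethyl-1,3-dioxolane-4,5-dicarboxylate; 12 methyl (4R)-4-(tert-butyldimethylsilyloxy)-2-oxotetradec-13-enoate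
Product: 19 (3R,4R,5S,8R)-8-(dec-9-en-1-yl)-3,4-dihydroxy-2,6-dioxo-1,7-dioxaspiro[4.4]nonane-4-carboxylic acid, via lithium enolate 15 (not isolated), via aldol adduct 16 (not isolated), via ring A lactone diester 17 (not isolated), via ring A lactone diacid 18 (not isolated)
Conditions: 14 (1.6 equiv), LiN(iPr)2 (1.5 equiv), THF, −78 °C; 12 (1.0 equiv), −78 °C, 1 h; CF3CO2H, −78 °C → rt, evaporate; CF3CO2H/H2O (9:1), 0 °C → rt, 5 h; C18 chromatography
Reagents that add atoms: none
Why: Lithium enolate aldol addition to the α-keto ester (the citrate-synthase-like C2–C3 union) sets C2 (R) by attack anti to the C1 ester on the dioxolane and C3 (S) through a lithium-chelated Zimmerman–Traxler chair with CO2Me axial and the C4 chain equatorial, after which acidolysis unmasks in the order silyl ether (O5 closes ring A on the methyl ester), tert-butyl esters, then the electron-poor acetonide (the freed C1 acid closes ring B on the tertiary C3–OH), the acetonide keeping O1 masked and the C1 carboxyl trans to C3 until ring A is in place.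

**Compound list**

1 | 9-bromonon-1-ene | C=CCCCCCCCBr | starting material
2 | (R)-epichlorohydrin, (2R)-2-(chloromethyl)oxirane | ClC[C@H]1CO1 | starting material
3 | non-8-en-1-ylmagnesium bromide | C=CCCCCCCC[Mg]Br | intermediate
4 | (2R)-1-chlorododec-11-en-2-ol | C=CCCCCCCCC[C@@H](O)CCl | intermediate
5 | (2R)-2-(dec-9-en-1-yl)oxirane | C=CCCCCCCCC[C@@H]1CO1 | intermediate
6 | 2-(tert-butyldimethylsilyl)-1,3-dithiane | CC(C)(C)[Si](C)(C)C1SCCCS1 | starting material
7 | methyl chloroformate | COC(=O)Cl | starting material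
8 | [2-(tert-butyldimethylsilyl)-1,3-dithian-2-yl]lithium | [Li]C1(SCCCS1)[Si](C)(C)C(C)(C)C | intermediate
9 | lithium (2R)-1-[2-(tert-butyldimethylsilyl)-1,3-dithian-2-yl]dodec-11-en-2-olate | C=CCCCCCCCC[C@@H](O[Li])CC1(SCCCS1)[Si](C)(C)C(C)(C)C | intermediate
10 | {2-[(2R)-2-(tert-butyldimethylsilyloxy)dodec-11-en-1-yl]-1,3-dithian-2-yl}lithium | C=CCCCCCCCC[C@@H](O[Si](C)(C)C(C)(C)C)CC1([Li])SCCCS1 | intermediate
11 | methyl 2-[(2R)-2-(tert-butyldimethylsilyloxy)dodec-11-en-1-yl]-1,3-dithiane-2-carboxylate | C=CCCCCCCCC[C@@H](O[Si](C)(C)C(C)(C)C)CC1(SCCCS1)C(=O)OC | intermediate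
12 | methyl (4R)-4-(tert-butyldimethylsilyloxy)-2-oxotetradec-13-enoate | C=CCCCCCCCC[C@@H](O[Si](C)(C)C(C)(C)C)CC(=O)C(=O)OC | intermediate
13 | di-tert-butyl L-tartrate, di-tert-butyl (2R,3R)-2,3-dihydroxybutanedioate | CC(C)(C)OC(=O)[C@H](O)[C@@H](O)C(=O)OC(C)(C)C | starting material
14 | di-tert-butyl (4R,5R)-2,2-dimethyl-1,3-dioxolane-4,5-dicarboxylate | CC(C)(C)OC(=O)[C@@H]1OC(C)(C)O[C@H]1C(=O)OC(C)(C)C | intermediate
15 | lithium enolate of 14, tert-butyl (4R)-5-[tert-butoxy(lithiooxy)methylidene]-2,2-dimethyl-1,3-dioxolane-4-carboxylate | CC(C)(C)OC(=O)[C@@H]1OC(C)(C)OC1=C(O[Li])OC(C)(C)C | intermediate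
16 | di-tert-butyl (4R,5R)-4-[(2S,4R)-4-(tert-butyldimethylsilyloxy)-2-hydroxy-1-methoxy-1-oxotetradec-13-en-2-yl]-2,2-dimethyl-1,3-dioxolane-4,5-dicarboxylate | C=CCCCCCCCC[C@@H](O[Si](C)(C)C(C)(C)C)C[C@@](O)(C(=O)OC)[C@]1(C(=O)OC(C)(C)C)OC(C)(C)O[C@H]1C(=O)OC(C)(C)C | intermediate
17 | di-tert-butyl (4R,5R)-4-[(3S,5R)-5-(dec-9-en-1-yl)-3-hydroxy-2-oxooxolan-3-yl]-2,2-dimethyl-1,3-dioxolane-4,5-dicarboxylate | C=CCCCCCCCC[C@@H]1C[C@@](O)(C(=O)O1)[C@]2(C(=O)OC(C)(C)C)OC(C)(C)O[C@H]2C(=O)OC(C)(C)C | intermediate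
18 | (2R,3R)-2-[(3S,5R)-5-(dec-9-en-1-yl)-3-hydroxy-2-oxooxolan-3-yl]-2,3-dihydroxybutanedioic acid | C=CCCCCCCCC[C@@H]1C[C@@](O)(C(=O)O1)[C@@](O)(C(=O)O)[C@@H](O)C(=O)O | intermediate
19 | (3R,4R,5S,8R)-8-(dec-9-en-1-yl)-3,4-dihydroxy-2,6-dioxo-1,7-dioxaspiro[4.4]nonane-4-carboxylic acid | C=CCCCCCCCC[C@@H]1C[C@@]2(OC(=O)[C@H](O)[C@]2(O)C(=O)O)C(=O)O1 | target

**Step count and risks**

Total step count: 5. Longest linear sequence: 4 (steps 1, 2, 3, 5).

Step 5 is the most likely to fail. The basic enolate may enolize 12 (with loss of silanol) instead of adding to it. The C3 face selectivity rests on a chelated chair that is predicted, not proven, for a β-silyloxy keto ester. The two lactones must sort themselves in one flask, and the terminal alkene may slowly add trifluoroacetic acid. The fallback changes the bond-forming mode and closes the rings one at a time. It sets out from 14, whose enolate is trapped with Me3SiCl as the silyl ketene acetal tert-butyl (4R)-5-[tert-butoxy(trimethylsilyloxy)methylidene]-2,2-dimethyl-1,3-dioxolane-4-carboxylate F1. F1 is added to 12 in a Mukaiyama aldol under SnCl4 (CH2Cl2, −78 °C; non-basic, keto ester chelated, open transition state). This comes back to the route at 16, now isolated and freed of its C3 epimer by chromatography. HF·pyridine in THF then gives 17 as an isolated compound (ring A closed on purpose while the acetonide still blocks ring B), and CF3CO2H/H2O takes 17 through 18 to 19.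

Step 2 is the second risk. Epoxide opening by the hindered silyl dithiane anion may be slow, the Brook shift may be incomplete (the alkoxide is then O-acylated to a carbonate), or the relayed carbanion may be protonated before acylation. The fallback is a stepwise umpolung without silyl relay. It sets out from 5: lithiated 1,3-dithiane (n-BuLi, THF, −30 °C) gives (2R)-1-(1,3-dithian-2-yl)dodec-11-en-2-ol F2. t-BuMe2SiCl and imidazole give tert-butyl{[(2R)-1-(1,3-dithian-2-yl)dodec-11-en-2-yl]oxy}dimethylsilane F3. A second lithiation (n-BuLi, THF, −30 °C) quenched with 7 comes back to the route at 11.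

Step 3 is the third risk. The oxidant may touch the alkene, the acid released may cleave the silyl ether (the freed alcohol then lactonizes to the enolized keto lactone, which is useless as an electrophile), or 12 may lose silanol on silica. The fallback avoids sulfur and installs the C3 oxygen by enolate oxidation. It sets out from 5:
- The aluminium enolate of tert-butyl acetate (LiN(iPr)2, then Et2AlCl, THF, −78 → −20 °C) opens the epoxide to tert-butyl (4R)-4-hydroxytetradec-13-enoate F4.
- Silylation (t-BuMe2SiCl, imidazole) gives tert-butyl (4R)-4-(tert-butyldimethylsilyloxy)tetradec-13-enoate F5.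
- KN(SiMe3)2 and 2-(phenylsulfonyl)-3-phenyloxaziridine give tert-butyl (4R)-4-(tert-butyldimethylsilyloxy)-2-hydroxytetradec-13-enoate F6 (both C2 epimers serve).
- Dess–Martin periodinane gives tert-butyl (4R)-4-(tert-butyldimethylsilyloxy)-2-oxotetradec-13-enoate F7.
- F7 takes the place of 12 in step 5 and gives the tri-tert-butyl aldol adduct di-tert-butyl (4R,5R)-4-[(2S,4R)-1-tert-butoxy-4-(tert-butyldimethylsilyloxy)-2-hydroxy-1-oxotetradec-13-en-2-yl]-2,2-dimethyl-1,3-dioxolane-4,5-dicarboxylate F8.
- Acidolysis of F8 in the same flask comes back to the route at 18 and so reaches 19.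

Further compounds
F1 | step 5 | tert-butyl (4R)-5-[tert-butoxy(trimethylsilyloxy)methylidene]-2,2-dimethyl-1,3-dioxolane-4-carboxylate | CC(C)(C)OC(=O)[C@@H]1OC(C)(C)OC1=C(O[Si](C)(C)C)OC(C)(C)C
F2 | step 2 | (2R)-1-(1,3-dithian-2-yl)dodec-11-en-2-ol | C=CCCCCCCCC[C@@H](O)CC1SCCCS1
F3 | step 2 | tert-butyl{[(2R)-1-(1,3-dithian-2-yl)dodec-11-en-2-yl]oxy}dimethylsilane | C=CCCCCCCCC[C@@H](O[Si](C)(C)C(C)(C)C)CC1SCCCS1
F4 | step 3 | tert-butyl (4R)-4-hydroxytetradec-13-enoate | C=CCCCCCCCC[C@@H](O)CCC(=O)OC(C)(C)C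
F5 | step 3 | tert-butyl (4R)-4-(tert-butyldimethylsilyloxy)tetradec-13-enoate | C=CCCCCCCCC[C@@H](O[Si](C)(C)C(C)(C)C)CCC(=O)OC(C)(C)C
F6 | step 3 | tert-butyl (4R)-4-(tert-butyldimethylsilyloxy)-2-hydroxytetradec-13-enoate (both C2 epimers) | C=CCCCCCCCC[C@@H](O[Si](C)(C)C(C)(C)C)CC(O)C(=O)OC(C)(C)C
F7 | step 3 | tert-butyl (4R)-4-(tert-butyldimethylsilyloxy)-2-oxotetradec-13-enoate | C=CCCCCCCCC[C@@H](O[Si](C)(C)C(C)(C)C)CC(=O)C(=O)OC(C)(C)C
F8 | step 3 | di-tert-butyl (4R,5R)-4-[(2S,4R)-1-tert-butoxy-4-(tert-butyldimethylsilyloxy)-2-hydroxy-1-oxotetradec-13-en-2-yl]-2,2-dimethyl-1,3-dioxolane-4,5-dicarboxylate | C=CCCCCCCCC[C@@H](O[Si](C)(C)C(C)(C)C)C[C@@](O)(C(=O)OC(C)(C)C)[C@]1(C(=O)OC(C)(C)C)OC(C)(C)O[C@H]1C(=O)OC(C)(C)C
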